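**Retrosynthetic overview** (flavone numbering is used for all chain atoms)
- Feature: ring A carries oxygen on C5, C6, C7, C8 and C8a, and its only carbon substituent sits on C4a. It is an acylphloroglucinol (O on C5, C7, C8a) whose two former chain methylenes, C6 and C8, each hold an extra methoxy group.
- Ring C (O1–C2) is opened to a 2,6-dihydroxyaryl 1,3-diketone whose two phenols are equivalent.
- Ring A (C4a–C5) is opened by a retro-Claisen step to a linear C9 triketo ester with C7 masked as a dimethyl ketal. Loss of one ketal methanol aromatises the ring.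
- The chain is cut at C4a–C8a. One half is the terminal dianion of 2-methoxy-1-(3-methoxyphenyl)butane-1,3-dione. The other is the imidazolide of a tetramethoxyglutaric half-ester, made from dimethyl 3-oxoglutarate by double diazo transfer, double O–H insertion, ketalisation and monohydrolysis.
- Ring order: ring B is bought, ring A forms in step 8, ring C forms in step 9.

Key step: step 8

Assumption: the target is achiral, and every intermediate with sp3 stereocentres is carried as a mixture of stereoisomers and keto–enol tautomers, so the SMILES carry no stereodescriptors.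

**Step 1**
Reactants: 1 dimethyl 3-oxoglutarate (dimethyl 3-oxopentanedioate)
Product: 2 dimethyl 2,4-bis(diazo)-3-oxopentanedioate
Conditions: 4-acetamidobenzenesulfonyl azide (2.3 equiv), Et3N (2.5 equiv), MeCN, 0 °C → rt; handled in solution behind a shield
Reagents that add atoms: 4-acetamidobenzenesulfonyl azide, CC(=O)Nc1ccc(cc1)S(=O)(=O)N=[N+]=[N-]
Why: Regitz diazo transfer: each methylene of 1 lies between a ketone and an ester, so its enolate attacks the terminal azide nitrogen, and the excess of azide should let the second transfer outrun base-induced cyclisation of the monodiazo ester to a 4-hydroxypyrazole.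

**Step 2**
Reactants: 2 dimethyl 2,4-bis(diazo)-3-oxopentanedioate
Product: 3 dimethyl 2,4-dimethoxy-3-oxopentanedioate (mixture of diastereomers)
Conditions: Rh2(OAc)4 (2 mol%), MeOH–ClCH2CH2Cl 1:4, 60 °C, slow addition of 2
Reagents that add atoms: methanol, CO
Why: Rhodium-carbenoid O–H insertion, well established for 2-diazo-3-oxo esters: each diazo carbon loses N2 to give an electrophilic carbenoid that the large excess of methanol captures (oxonium ylide, then proton shift) faster than Wolff rearrangement or reaction with a second diazo group, and the two new stereocentres need no control because both are erased in step 8.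

**Step 3**
Reactants: 3 dimethyl 2,4-dimethoxy-3-oxopentanedioate
Product: 4 dimethyl 2,3,3,4-tetramethoxypentanedioate (mixture of diastereomers)
Conditions: HC(OMe)3 (8 equiv), MeOH, H2SO4 (10 mol%), 50 °C; Et3N quench before concentration
Reagents that add atoms: trimethyl orthoformate, COC(OC)OC; methanol (solvent, exchanges with the orthoformate), CO
Why: Acid-catalysed ketalisation with an orthoester as water scavenger: the ketone between two inductively withdrawing CH(OMe)CO2Me groups is highly electrophilic, so the ketal should be favoured at equilibrium in methanol, and neutralising the acid before concentration should prevent loss of methanol to the enol ether.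

**Step 4**
Reactants: 4 dimethyl 2,3,3,4-tetramethoxypentanedioate
Product: 5 2,3,3,4-tetramethoxypentanedioic acid monomethyl ester (2,3,3,4,5-pentamethoxy-5-oxopentanoic acid)
Conditions: KOH (1.0 equiv), THF–H2O, 0 °C; cold 1 M HCl to pH 2
Reagents that add atoms: potassium hydroxide, [K+].[OH-]
Why: Selective monosaponification of a symmetric diester (BAc2): with one equivalent of hydroxide at 0 °C the first carboxylate slows attack on the second ester, hydrolysis of the activated α-methoxy ester is much faster than α-deprotonation, and the ketal, flanked by electron-poor carbons, tolerates base and the brief cold acidification.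

**Step 5**
Reactants: 6 3-methoxyphenylmagnesium bromide; 7 N,2-dimethoxy-N-methylacetamide
Product: 8 2-methoxy-1-(3-methoxyphenyl)ethan-1-one
Conditions: THF, 0 °C → rt; 1 M HCl
Reagents that add atoms: none
Why: Weinreb ketone synthesis: the aryl Grignard reagent adds once to give a magnesium-chelated tetrahedral adduct that collapses to the ketone only on acidic work-up, so no tertiary alcohol should form.

**Step 6**
Reactants: 8 2-methoxy-1-(3-methoxyphenyl)ethan-1-one; 9 1-acetyl-1H-benzotriazole
Product: 10 2-methoxy-1-(3-methoxyphenyl)butane-1,3-dione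
Conditions: MgBr2·OEt2 (2.5 equiv), iPr2NEt (3 equiv), CH2Cl2, rt; 1 M HCl
Reagents that add atoms: none
Why: Soft-enolisation C-acylation (crossed Claisen type): 8 has a single enolisable carbon, so no regiochemical ambiguity arises, chelation of magnesium by the carbonyl and α-methoxy oxygens makes that CH2 acidic enough for the amine, and the product is held as its magnesium diketonate, which blocks a second acylation.

**Step 7**
Reactants: 5 2,3,3,4-tetramethoxypentanedioic acid monomethyl ester; 10 2-methoxy-1-(3-methoxyphenyl)butane-1,3-dione
Product: 13 methyl 2,3,3,4,8-pentamethoxy-9-(3-methoxyphenyl)-5,7,9-trioxononanoate (stereoisomer/tautomer mixture), via acyl imidazole 11 (not isolated), via dilithium dienediolate 12 (not isolated)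
Conditions: flask A: 5, CDI (1.0 equiv), THF, rt, then N2 sparge to expel CO2; flask B: 10 (3.2 equiv), LiN(iPr)2 (6.6 equiv), THF, −78 → 0 °C; A into B at −78 °C; cold 1 M HCl to pH 4
Reagents that add atoms: 1,1'-carbonyldiimidazole, O=C(n1ccnc1)n1ccnc1 (imidazolyl group of 11 only); lithium diisopropylamide, [Li+].CC(C)[N-]C(C)C (lithium of 12 only)
Why: γ-Acylation of a 1,3-diketone dianion with an N-acylimidazole: the second deprotonation of 10 can only occur at the methyl group, and the resulting terminal carbanion attacks the imidazolide much faster than the methyl ester at −78 °C, so the glutarate is extended at one end only; of the 3.2 equivalents of 12 one is spent on the N–H of the liberated imidazole and one on the acidic C4a methylene of the product (10 is recovered), and the ketal leaves no strongly acidic hydrogen in 11.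

**Step 8**
Reactants: 13 methyl 2,3,3,4,8-pentamethoxy-9-(3-methoxyphenyl)-5,7,9-trioxononanoate
Product: 15 1-(2,6-dihydroxy-3,4,5-trimethoxyphenyl)-2-methoxy-3-(3-methoxyphenyl)propane-1,3-dione, via acylcyclohexanedione 14 (not isolated)
Conditions: Mg(OMe)2 (4 equiv), MeOH, rt → 65 °C; then 2 M HCl, 0 °C → rt
Reagents that add atoms: none
Why: Proposed new method: Mg(OMe)2 deprotonates 13 at the C4a methylene (chain C6, between the C4 and C8a carbonyls) and at C3-H to give a doubly chelated magnesium enolate, the C4a carbon adds to the terminal ester carbonyl C5, which magnesium can activate through the carbonyl and α-methoxy oxygens, and loss of methoxide forms the C4a–C5 bond of 14. Deprotonation of 14 to its tricarbonyl anion makes the closure irreversible, and enolisation towards C6 or C8 with expulsion of one methoxy group from the C7 ketal (on heating in base, completed by the acid treatment) aromatises the ring to the symmetric ketone 15 with exactly one methoxy group left on C7. The closest known reaction type is the Mg(OMe)2-mediated Claisen cyclisation of 3,5,7-triketo esters, and of the pyranones derived from them, to acylphloroglucinols; what has not been shown is this closure on a chain that bears methoxy groups on C3, C6 and C8 and aromatises by loss of methanol from a ketal. Ring A closes 6-exo-trig at the ester carbonyl (allowed whether the delocalised enolate is drawn enolendo or enolexo) and is helped by the gem-dimethoxy carbon in the tether; no stereocentre is created, those at C6 and C8 are erased, and the one at C3 is labile and vanishes in step 9. The step needs C-acylation at C4a to beat aldol folding, lactonisation and retro-Claisen cleavage: C6 and C8 are not deprotonated by this base and an aldol through them would give a quaternary methoxy carbon that cannot dehydrate to an arene and so reverts, an enol lactone formed through the C8a oxygen is reopened by methoxide whereas 14 is drained off as its anion, and both 1,3-diketone units are shielded from methoxide as magnesium enolates. Because the C8a carbonyl is locked in that enolate and the ester is not enolised, the ketal should survive until the ring is closed, so no alkene geometry has to be controlled.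

**Step 9**
Reactants: 15 1-(2,6-dihydroxy-3,4,5-trimethoxyphenyl)-2-methoxy-3-(3-methoxyphenyl)propane-1,3-dione
Product: 16 emmaosunin, 5-hydroxy-3,6,7,8-tetramethoxy-2-(3-methoxyphenyl)-4H-chromen-4-one
Conditions: TsOH·H2O (20 mol%), PhMe, 110 °C, Dean–Stark
Reagents that add atoms: none
Why: Acid-catalysed cyclodehydration of an o-hydroxyaryl 1,3-diketone, the closing stage of a Baker–Venkataraman flavone synthesis: either of the two equivalent phenols adds to the aroyl carbonyl (6-exo-trig), the hemiketal loses water to give ring C, the other phenol ends as the hydrogen-bonded C5-OH, any Wessely–Moser ring opening and reclosure is degenerate for this substitution pattern, and the last stereocentre (C3) becomes sp2.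

**Compound list**
1 | dimethyl 3-oxoglutarate | COC(=O)CC(=O)CC(=O)OC | starting material
2 | dimethyl 2,4-bis(diazo)-3-oxopentanedioate | COC(=O)C(=[N+]=[N-])C(=O)C(=[N+]=[N-])C(=O)OC | intermediate
3 | dimethyl 2,4-dimethoxy-3-oxopentanedioate | COC(=O)C(OC)C(=O)C(OC)C(=O)OC | intermediate
4 | dimethyl 2,3,3,4-tetramethoxypentanedioate | COC(=O)C(OC)C(OC)(OC)C(OC)C(=O)OC | intermediate
5 | 2,3,3,4-tetramethoxypentanedioic acid monomethyl ester | COC(=O)C(OC)C(OC)(OC)C(OC)C(=O)O | intermediate
6 | 3-methoxyphenylmagnesium bromide | COc1cccc([Mg]Br)c1 | starting material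
7 | N,2-dimethoxy-N-methylacetamide | COCC(=O)N(C)OC | starting material
8 | 2-methoxy-1-(3-methoxyphenyl)ethan-1-one | COCC(=O)c1cccc(OC)c1 | intermediate
9 | 1-acetyl-1H-benzotriazole | CC(=O)n1nnc2ccccc21 | starting material
10 | 2-methoxy-1-(3-methoxyphenyl)butane-1,3-dione | COc1cccc(C(=O)C(OC)C(C)=O)c1 | intermediate
11 | methyl 5-(1H-imidazol-1-yl)-2,3,3,4-tetramethoxy-5-oxopentanoate | COC(=O)C(OC)C(OC)(OC)C(OC)C(=O)n1ccnc1 | intermediate
12 | dilithium 2-methoxy-1-(3-methoxyphenyl)buta-1,3-diene-1,3-diolate | [Li+].[Li+].C=C([O-])C(OC)=C([O-])c1cccc(OC)c1 | intermediate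
13 | methyl 2,3,3,4,8-pentamethoxy-9-(3-methoxyphenyl)-5,7,9-trioxononanoate | COc1cccc(C(=O)C(OC)C(=O)CC(=O)C(OC)C(OC)(OC)C(OC)C(=O)OC)c1 | intermediate
14 | 4,5,5,6-tetramethoxy-2-[2-methoxy-3-(3-methoxyphenyl)-3-oxopropanoyl]cyclohexane-1,3-dione | COc1cccc(C(=O)C(OC)C(=O)C2C(=O)C(OC)C(OC)(OC)C(OC)C2=O)c1 | intermediate
15 | 1-(2,6-dihydroxy-3,4,5-trimethoxyphenyl)-2-methoxy-3-(3-methoxyphenyl)propane-1,3-dione | COc1cccc(C(=O)C(OC)C(=O)c2c(O)c(OC)c(OC)c(OC)c2O)c1 | intermediate
16 | emmaosunin | COc1cccc(-c2oc3c(OC)c(OC)c(OC)c(O)c3c(=O)c2OC)c1 | target

**Total step count:** 9. **Longest linear sequence:** 7 steps (1, 2, 3, 4, 7, 8, 9).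

**Steps most likely to fail**

Step 8 (proposed new method). Four processes could spoil it:
- The chain may fold through oxygen instead of carbon.
- It may fragment by retro-Claisen cleavage at the α-methoxy diketone.
- It may lose methanol from the ketal before closure.
- Closure may simply be too slow for a hindered magnesium enolate.

Incomplete aromatisation is not a failure, because the acid of step 9 would finish it.

The fallback uses known chemistry and takes ring A from an arene. It sets out from 8 and comes back at 16.
- Commercial 2,4,6-trimethoxybenzoic acid is converted with (COCl)2 and catalytic DMF into 2,4,6-trimethoxybenzoyl chloride F1.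
- C-acylation of the magnesium enolate of 8 under the step 6 protocol should give 2-methoxy-1-(3-methoxyphenyl)-3-(2,4,6-trimethoxyphenyl)propane-1,3-dione F2.
- Chelation-directed cleavage of one methyl ether ortho to the aryl ketone (BCl3, CH2Cl2, −78 → 0 °C) gives 1-(2-hydroxy-4,6-dimethoxyphenyl)-2-methoxy-3-(3-methoxyphenyl)propane-1,3-dione F3.
- Cyclodehydration (TsOH, PhMe) gives 3,5,7-trimethoxy-2-(3-methoxyphenyl)-4H-chromen-4-one F4.
- Electrophilic bromination of the strongly activated ring A (NBS, 2.2 equiv, DMF) gives 6,8-dibromo-3,5,7-trimethoxy-2-(3-methoxyphenyl)-4H-chromen-4-one F5.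
- Ullmann-type methoxylation (NaOMe, CuBr, DMF–MeOH, 110 °C) gives 3,5,6,7,8-pentamethoxy-2-(3-methoxyphenyl)-4H-chromen-4-one F6.
- Selective cleavage of the peri C5 methyl ether (BCl3, CH2Cl2) then gives 16.

Step 7. The strongly basic dianion may abstract the α-proton of the acyl imidazole, which would trigger β-elimination of methoxide from the ketal. Acylation may also spread to the methyl ester.

The fallback replaces the dianion by its neutral silyl equivalent. It sets out from 10 and 5 and comes back at 13.
- 10 is silylated (TMSCl, Et3N) to 3-methoxy-4-(3-methoxyphenyl)-4-(trimethylsilyloxy)but-3-en-2-one F7.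
- Treatment with LiN(iPr)2 and TMSCl at −78 °C gives 2-methoxy-1-(3-methoxyphenyl)-1,3-bis(trimethylsilyloxy)buta-1,3-diene F8.
- 5 is converted with (COCl)2 and catalytic DMF into methyl 5-chloro-2,3,3,4-tetramethoxy-5-oxopentanoate F9.
- F8 and F9 are combined in CH2Cl2 (−78 °C → rt). The terminal carbon of the bis-silyl dienol ether is acylated without any base present, and mild aqueous work-up gives 13.

Step 3. Ionisation of the hemiketal to a destabilised, crowded oxocarbenium ion may be too slow. The ketal may also lose methanol to the enol ether.

The fallback swaps equilibrium ketalisation for an oxidatively driven exchange. It sets out from 3 and comes back at 4.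
- Propane-1,3-dithiol and BF3·OEt2 in CH2Cl2 give dimethyl 2,2'-(1,3-dithiane-2,2-diyl)bis(2-methoxyacetate) F10.
- Hypervalent-iodine cleavage of the dithiane in methanol (PhI(OCOCF3)2, MeOH, 0 °C) replaces both C–S bonds irreversibly by methoxy groups to give 4.

**Further compounds**
F1 | step 8 | 2,4,6-trimethoxybenzoyl chloride | COc1cc(OC)c(C(Cl)=O)c(OC)c1
F2 | step 8 | 2-methoxy-1-(3-methoxyphenyl)-3-(2,4,6-trimethoxyphenyl)propane-1,3-dione | COc1cccc(C(=O)C(OC)C(=O)c2c(OC)cc(OC)cc2OC)c1
F3 | step 8 | 1-(2-hydroxy-4,6-dimethoxyphenyl)-2-methoxy-3-(3-methoxyphenyl)propane-1,3-dione | COc1cccc(C(=O)C(OC)C(=O)c2c(O)cc(OC)cc2OC)c1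
F4 | step 8 | 3,5,7-trimethoxy-2-(3-methoxyphenyl)-4H-chromen-4-one | COc1cccc(-c2oc3cc(OC)cc(OC)c3c(=O)c2OC)c1
F5 | step 8 | 6,8-dibromo-3,5,7-trimethoxy-2-(3-methoxyphenyl)-4H-chromen-4-one | COc1cccc(-c2oc3c(Br)c(OC)c(Br)c(OC)c3c(=O)c2OC)c1
F6 | step 8 | 3,5,6,7,8-pentamethoxy-2-(3-methoxyphenyl)-4H-chromen-4-one | COc1cccc(-c2oc3c(OC)c(OC)c(OC)c(OC)c3c(=O)c2OC)c1
F7 | step 7 | 3-methoxy-4-(3-methoxyphenyl)-4-(trimethylsilyloxy)but-3-en-2-one | CC(=O)C(OC)=C(O[Si](C)(C)C)c1cccc(OC)c1
F8 | step 7 | 2-methoxy-1-(3-methoxyphenyl)-1,3-bis(trimethylsilyloxy)buta-1,3-diene | C=C(O[Si](C)(C)C)C(OC)=C(O[Si](C)(C)C)c1cccc(OC)c1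
F9 | step 7 | methyl 5-chloro-2,3,3,4-tetramethoxy-5-oxopentanoate | COC(=O)C(OC)C(OC)(OC)C(OC)C(Cl)=O
F10 | step 3 | dimethyl 2,2'-(1,3-dithiane-2,2-diyl)bis(2-methoxyacetate) | COC(=O)C(OC)C1(C(OC)C(=O)OC)SCCCS1
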